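Pakyonol's 20-membered ring is opened at the aryl C–O bond between the oxygen of the para-disubstituted ring B and the carbon of anisole ring A that lies ortho to OMe and meta to the CH2CH2 chain. Because this ether joins two 4-alkylphenol units, it can be formed by oxidative phenol coupling: Tl(NO3)3 oxidises a 2,6-dibromophenol (ring A), the oxygen of a 2,6-dichlorophenol (ring B) adds ipso to bromine, and the macrocycle closes in one operation with the halogens fixing the direction. The precursor is a linear bis(bibenzyl) with one dibromophenol and one dichlorophenol terminus, built from four purchased arenes by two Wittig olefinations and one SNAr etherification; ring C stays benzyl-protected.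

Key step: step 12

Remark on the chemistry: rings are lettered A (anisole ring), B (para-disubstituted ring), C (hydroxylated ring) and D (meta-disubstituted ring). The stilbenes 5, 8 and 14 are carried as E/Z mixtures and written without alkene geometry, because both alkenes are saturated in step 10.

Step 1
Reactants: 1 3,5-dibromo-4-hydroxybenzaldehyde
Product: 2 3,5-dibromo-4-(methoxymethoxy)benzaldehyde
Conditions: MOMCl, i-Pr2NEt, CH2Cl2, 0 °C → rt
Reagents that add atoms: chloromethyl methyl ether, COCCl
Why: Williamson-type O-alkylation in which the acidic dibromophenoxide, although flanked by two bromines, is captured by the very reactive chloromethyl ether, giving a base-stable acetal for the olefination and SNAr steps.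

Step 2
Reactants: 3 3-hydroxybenzyl alcohol
Product: 4 (3-hydroxybenzyl)triphenylphosphonium bromide
Conditions: PPh3·HBr, MeCN, reflux
Reagents that add atoms: triphenylphosphine hydrobromide, Br.c1ccc(cc1)P(c1ccccc1)c1ccccc1
Why: Acid-mediated substitution of the benzylic hydroxyl by triphenylphosphine (phosphonium salt formation), which leaves the phenol untouched, so no protection is needed.

Step 3
Reactants: 2 3,5-dibromo-4-(methoxymethoxy)benzaldehyde; 4 (3-hydroxybenzyl)triphenylphosphonium bromide
Product: 5 3-[2-(3,5-dibromo-4-(methoxymethoxy)phenyl)ethenyl]phenol (E/Z mixture)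
Conditions: t-BuOK (2.2 equiv), THF, 0 °C → rt; aq NH4Cl
Reagents that add atoms: none
Why: Wittig olefination in which two equivalents of base generate the phenoxide ylide, which condenses with the unhindered aldehyde (bromines meta to CHO); the alkene geometry is irrelevant because the double bond is reduced in step 10.

Step 4
Reactants: 6 4-fluoro-3-hydroxybenzaldehyde
Product: 7 3-(benzyloxy)-4-fluorobenzaldehyde
Conditions: BnBr, K2CO3, DMF, rt
Reagents that add atoms: benzyl bromide, BrCc1ccccc1
Why: Williamson ether synthesis on the phenol, with the aryl fluoride inert to carbonate at room temperature.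

Step 5
Reactants: 5 3-[2-(3,5-dibromo-4-(methoxymethoxy)phenyl)ethenyl]phenol; 7 3-(benzyloxy)-4-fluorobenzaldehyde
Product: 8 3-(benzyloxy)-4-{3-[2-(3,5-dibromo-4-(methoxymethoxy)phenyl)ethenyl]phenoxy}benzaldehyde (E/Z mixture)
Conditions: Cs2CO3, DMSO, 110 °C
Reagents that add atoms: none
Why: Nucleophilic aromatic substitution (addition–elimination) in which the phenoxide of 5 displaces the fluoride para to the formyl group of 7 through a Meisenheimer intermediate, while the unactivated aryl bromides, the MOM acetal, the benzyl ether and the alkene tolerate carbonate base.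

Step 6
Reactants: 9 3,5-dichloro-4-hydroxybenzaldehyde
Product: 10 3,5-dichloro-4-(methoxymethoxy)benzaldehyde
Conditions: MOMCl, i-Pr2NEt, CH2Cl2, 0 °C → rt
Reagents that add atoms: chloromethyl methyl ether, COCCl
Why: Williamson-type O-alkylation of the acidic dichlorophenol, which masks the phenoxide that would otherwise sit para to the later ylide carbon and could expel triphenylphosphine as a quinone methide.

Step 7
Reactants: 10 3,5-dichloro-4-(methoxymethoxy)benzaldehyde
Product: 11 [3,5-dichloro-4-(methoxymethoxy)phenyl]methanol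
Conditions: NaBH4, MeOH/THF, 0 °C
Reagents that add atoms: none
Why: Borohydride reduction of the aldehyde to the benzylic alcohol, with aryl chlorides and the MOM acetal inert.

Step 8
Reactants: 11 [3,5-dichloro-4-(methoxymethoxy)phenyl]methanol
Product: 13 [3,5-dichloro-4-(methoxymethoxy)benzyl]triphenylphosphonium bromide, via benzylic bromide 12 (not isolated)
Conditions: PPh3 (1.1 equiv), CBr4 (1.1 equiv), MeCN, 0 °C → rt; then PPh3 (1.3 equiv), 80 °C; precipitation from toluene/Et2O
Reagents that add atoms: carbon tetrabromide, BrC(Br)(Br)Br; triphenylphosphine, c1ccc(cc1)P(c1ccccc1)c1ccccc1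
Why: The Appel reaction makes the benzylic bromide under neutral conditions that spare the acid-labile MOM acetal, and SN2 quaternisation of the added triphenylphosphine then gives the salt in the same flask.

Step 9
Reactants: 8 3-(benzyloxy)-4-{3-[2-(3,5-dibromo-4-(methoxymethoxy)phenyl)ethenyl]phenoxy}benzaldehyde; 13 [3,5-dichloro-4-(methoxymethoxy)benzyl]triphenylphosphonium bromide
Product: 14 2-(benzyloxy)-1-{3-[2-(3,5-dibromo-4-(methoxymethoxy)phenyl)ethenyl]phenoxy}-4-[2-(3,5-dichloro-4-(methoxymethoxy)phenyl)ethenyl]benzene (E/Z mixtures)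
Conditions: t-BuOK, THF, 0 °C → rt
Reagents that add atoms: none
Why: Wittig olefination of the semi-stabilised benzylic ylide with the aryl aldehyde; the acetals, benzyl ether, aryl halides and existing alkene are inert to the base, and the geometry again does not matter.

Step 10
Reactants: 14 bis-stilbene
Product: 15 2-(benzyloxy)-1-{3-[2-(3,5-dibromo-4-(methoxymethoxy)phenyl)ethyl]phenoxy}-4-[2-(3,5-dichloro-4-(methoxymethoxy)phenyl)ethyl]benzene
Conditions: TsNHNH2 (excess), NaOAc, DME/H2O, reflux
Reagents that add atoms: none
Why: Diimide reduction (concerted syn hydrogen transfer from HN=NH made in the flask) saturates both alkenes without touching C–Br, C–Cl or the benzyl ether, which catalytic hydrogenation would endanger, and the acetate buffer protects the MOM acetals.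

Step 11
Reactants: 15 bis-MOM bis(bibenzyl)
Product: 16 2,6-dibromo-4-[2-(3-{2-(benzyloxy)-4-[2-(3,5-dichloro-4-hydroxyphenyl)ethyl]phenoxy}phenyl)ethyl]phenol
Conditions: conc. HCl, MeOH/THF, 50 °C
Reagents that add atoms: none
Why: Acid-catalysed acetal exchange with methanol (MOM cleavage) frees both halophenols, while the benzyl ether, the diaryl ether and the aryl halides are stable.

Step 12
Reactants: 16 seco bis(bibenzyl) with a 2,6-dibromophenol terminus (ring A) and a 2,6-dichlorophenol terminus (ring B)
Product: 18 halogenated macrocyclic phenol (ring A OH flanked by Br and the new aryloxy group), via methoxydienone macrocycle 17 (not isolated)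
Conditions: Tl(NO3)3·3H2O (3 equiv), MeOH/CH2Cl2 (1:4), 1 mM, −20 → 0 °C; then Zn dust, AcOH, rt
Reagents that add atoms: none
Why: Trivalent thallium oxidises the more easily oxidised 2,6-dibromophenol of ring A to a phenoxonium-type species, the hydroxyl oxygen of the 2,6-dichlorophenol of ring B adds to its ortho carbon ipso to bromine, and loss of that bromine rearomatises ring A; excess oxidant in methanol turns the new phenol into the 4-methoxycyclohexa-2,5-dienone 17, which zinc in acetic acid reduces back to the phenol 18 (as it does any uncyclised quinol ether, so unreacted 16 should be recoverable). The closest known reaction type is the Tl(NO3)3-mediated oxidative coupling of bis(2,6-dihalophenols) to isodityrosine-type macrocyclic diaryl ethers. The only ring formed, the 20-membered macrocycle, closes end-to-end by intramolecular C–O bond formation across a flexible, nearly strain-free tether, favoured by high dilution. No stereocentre is created in the product; the quaternary carbon of 17 is racemic and disappears on reduction. The step needs directional selectivity (ring B as oxygen donor, ring A as carbon acceptor), secured by the lower oxidation potential of the dibromophenol and the better leaving ability of bromine over chlorine; the two ortho carbons of ring A are equivalent, the four ortho halogens block C–C coupling, and the aryl ethers of rings C and D are much harder to oxidise than the free phenols.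

Step 13
Reactants: 18 halogenated macrocyclic phenol
Product: 19 halogenated macrocyclic methyl ether
Conditions: MeI, K2CO3, DMF, rt
Reagents that add atoms: iodomethane, CI
Why: Williamson O-methylation of the only free phenol, which is acidic enough (ortho bromine and aryloxy group) to be alkylated readily despite its two ortho substituents.

Step 14
Reactants: 19 halogenated macrocyclic methyl ether
Product: 20 pakyonol
Conditions: H2 (3 atm), 10% Pd/C, NaOAc (excess), MeOH/THF, rt → 40 °C
Reagents that add atoms: none
Why: Palladium-catalysed hydrogenolysis cleaves the aryl C–Br bond, both aryl C–Cl bonds (hydrodehalogenation) and the benzylic C–O bond in one operation, with sodium acetate neutralising HBr and HCl; an acetate rather than an amine base is chosen because amines retard O-debenzylation on Pd/C, and the methyl and diaryl ethers are not cleaved.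

Compound list
1 | 3,5-dibromo-4-hydroxybenzaldehyde | O=Cc1cc(Br)c(O)c(Br)c1 | starting material
2 | 3,5-dibromo-4-(methoxymethoxy)benzaldehyde | COCOc1c(Br)cc(C=O)cc1Br | intermediate
3 | 3-hydroxybenzyl alcohol | OCc1cccc(O)c1 | starting material
4 | (3-hydroxybenzyl)triphenylphosphonium bromide | Oc1cccc(C[P+](c2ccccc2)(c2ccccc2)c2ccccc2)c1.[Br-] | intermediate
5 | 3-[2-(3,5-dibromo-4-(methoxymethoxy)phenyl)ethenyl]phenol, E/Z mixture | Oc1cccc(C=Cc2cc(Br)c(OCOC)c(Br)c2)c1 | intermediate
6 | 4-fluoro-3-hydroxybenzaldehyde | O=Cc1ccc(F)c(O)c1 | starting material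
7 | 3-(benzyloxy)-4-fluorobenzaldehyde | O=Cc1ccc(F)c(OCc2ccccc2)c1 | intermediate
8 | 3-(benzyloxy)-4-{3-[2-(3,5-dibromo-4-(methoxymethoxy)phenyl)ethenyl]phenoxy}benzaldehyde, E/Z mixture | O=Cc1ccc(Oc2cccc(C=Cc3cc(Br)c(OCOC)c(Br)c3)c2)c(OCc2ccccc2)c1 | intermediate
9 | 3,5-dichloro-4-hydroxybenzaldehyde | O=Cc1cc(Cl)c(O)c(Cl)c1 | starting material
10 | 3,5-dichloro-4-(methoxymethoxy)benzaldehyde | COCOc1c(Cl)cc(C=O)cc1Cl | intermediate
11 | [3,5-dichloro-4-(methoxymethoxy)phenyl]methanol | COCOc1c(Cl)cc(CO)cc1Cl | intermediate
12 | 5-(bromomethyl)-1,3-dichloro-2-(methoxymethoxy)benzene (benzylic bromide) | COCOc1c(Cl)cc(CBr)cc1Cl | intermediate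
13 | [3,5-dichloro-4-(methoxymethoxy)benzyl]triphenylphosphonium bromide | COCOc1c(Cl)cc(C[P+](c2ccccc2)(c2ccccc2)c2ccccc2)cc1Cl.[Br-] | intermediate
14 | 2-(benzyloxy)-1-{3-[2-(3,5-dibromo-4-(methoxymethoxy)phenyl)ethenyl]phenoxy}-4-[2-(3,5-dichloro-4-(methoxymethoxy)phenyl)ethenyl]benzene, E/Z mixtures at both alkenes | COCOc1c(Cl)cc(C=Cc2ccc(Oc3cccc(C=Cc4cc(Br)c(OCOC)c(Br)c4)c3)c(OCc3ccccc3)c2)cc1Cl | intermediate
15 | 2-(benzyloxy)-1-{3-[2-(3,5-dibromo-4-(methoxymethoxy)phenyl)ethyl]phenoxy}-4-[2-(3,5-dichloro-4-(methoxymethoxy)phenyl)ethyl]benzene | COCOc1c(Cl)cc(CCc2ccc(Oc3cccc(CCc4cc(Br)c(OCOC)c(Br)c4)c3)c(OCc3ccccc3)c2)cc1Cl | intermediate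
16 | 2,6-dibromo-4-[2-(3-{2-(benzyloxy)-4-[2-(3,5-dichloro-4-hydroxyphenyl)ethyl]phenoxy}phenyl)ethyl]phenol (seco bisphenol) | Oc1c(Cl)cc(CCc2ccc(Oc3cccc(CCc4cc(Br)c(O)c(Br)c4)c3)c(OCc3ccccc3)c2)cc1Cl | intermediate
17 | methoxydienone macrocycle: 18 with ring A as a 2-aryloxy-6-bromo-4-methoxy-4-alkylcyclohexa-2,5-dienone, racemic at the methoxy-bearing carbon | O=C1C(Br)=CC2(OC)C=C1Oc1c(Cl)cc(cc1Cl)CCc1ccc(c(OCc3ccccc3)c1)Oc1cccc(c1)CC2 | intermediate
18 | halogenated macrocyclic phenol: 20-membered ring; ring A a 2-aryloxy-6-bromo-4-alkylphenol, ring B 2,6-dichloro on either side of the ether oxygen, ring C with OBn ortho to its ether oxygen, ring D meta-disubstituted | Oc1c(Br)cc2cc1Oc1c(Cl)cc(cc1Cl)CCc1ccc(c(OCc3ccccc3)c1)Oc1cccc(c1)CC2 | intermediate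
19 | halogenated macrocyclic methyl ether (18 with OMe in place of the ring A OH) | COc1c(Br)cc2cc1Oc1c(Cl)cc(cc1Cl)CCc1ccc(c(OCc3ccccc3)c1)Oc1cccc(c1)CC2 | intermediate
20 | pakyonol | COc1ccc2cc1Oc1ccc(cc1)CCc1ccc(c(O)c1)Oc1cccc(c1)CC2 | target

Total step count: 14 steps.
Longest linear sequence: 9 steps (1 → 2 → 5 → 8 → 14 → 15 → 16 → 18 → 19 → 20; the branch from 9 through 10, 11 and 13 is equally long).

Steps most likely to fail

1. Step 12 (oxidative macrocyclisation). Intermolecular coupling to oligomers may compete with the end-to-end closure, oxidation may stop at quinol ethers without C–O bond formation, or coupling may run in the reverse sense with loss of chlorine. The fallback closes the same diaryl ether by an intramolecular Ullmann etherification, with the oxygen now placed on ring A and a bromide on ring B. It sets out from phosphonium salt 4 and fluoroaldehyde 7 and comes back to the route at 20. Purchased isovanillin is protected with MOMCl/i-Pr2NEt to give 4-methoxy-3-(methoxymethoxy)benzaldehyde F1. Wittig olefination of F1 with 4 (t-BuOK, THF) should give the stilbene phenol 3-{2-[4-methoxy-3-(methoxymethoxy)phenyl]ethenyl}phenol F2. SNAr of F2 with 7 (Cs2CO3, DMSO, 110 °C) should give the diaryl ether aldehyde F3. Wittig olefination of F3 with purchased (4-bromobenzyl)triphenylphosphonium bromide should give the bromo bis-stilbene F4. Diimide reduction (TsNHNH2, NaOAc, DME/H2O, reflux) should give the bromo bis(bibenzyl) MOM ether F5, and HCl in MeOH should free the seco bromo phenol F6. Treatment with CuI, N,N-dimethylglycine and Cs2CO3 in dioxane at 100 °C under high dilution should close the macrocycle to O-benzylpakyonol F7, and H2 over Pd/C in EtOAc/MeOH then removes the benzyl group to give 20.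

2. Step 14 (global hydrogenolysis). Hydrodechlorination of the two hindered chlorines may stall, or the benzyl ether may survive, so that partly reduced mixtures result. The fallback separates the two tasks; it sets out from 19 and comes back at 20. BCl3 with pentamethylbenzene in CH2Cl2 at −78 °C should cleave the benzyl ether selectively to the halogenated macrocyclic diol monomethyl ether F8. With no benzyl ether left, H2 over Pd/C with Et3N in MeOH/THF can then be used for the hydrodehalogenation, which gives 20.

3. Step 5 (SNAr etherification). Fluoride displacement on the ring bearing the ortho benzyloxy group may be slow, and the aldehyde may be consumed by side reactions at the temperature needed. The fallback uses a more strongly activated electrophile and adjusts the oxidation level afterwards; it sets out from phenol 5 and comes back at 8. Purchased 4-fluoro-3-hydroxybenzonitrile is benzylated (BnBr, K2CO3, DMF) to 3-(benzyloxy)-4-fluorobenzonitrile F9. SNAr with 5 (K2CO3, DMSO, 90 °C) should give the diaryl ether nitrile F10. Reduction with i-Bu2AlH in toluene at −78 °C, followed by mild aqueous hydrolysis of the imine, should then give aldehyde 8.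

Further compounds
F1 | step 12 | 4-methoxy-3-(methoxymethoxy)benzaldehyde | COCOc1cc(C=O)ccc1OC
F2 | step 12 | 3-{2-[4-methoxy-3-(methoxymethoxy)phenyl]ethenyl}phenol, E/Z mixture | Oc1cccc(C=Cc2ccc(OC)c(OCOC)c2)c1
F3 | step 12 | 3-(benzyloxy)-4-{3-[2-(4-methoxy-3-(methoxymethoxy)phenyl)ethenyl]phenoxy}benzaldehyde, E/Z mixture | O=Cc1ccc(Oc2cccc(C=Cc3ccc(OC)c(OCOC)c3)c2)c(OCc2ccccc2)c1
F4 | step 12 | 2-(benzyloxy)-4-[2-(4-bromophenyl)ethenyl]-1-{3-[2-(4-methoxy-3-(methoxymethoxy)phenyl)ethenyl]phenoxy}benzene, E/Z mixtures | COCOc1cc(C=Cc2cccc(Oc3ccc(C=Cc4ccc(Br)cc4)cc3OCc3ccccc3)c2)ccc1OC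
F5 | step 12 | 2-(benzyloxy)-4-[2-(4-bromophenyl)ethyl]-1-{3-[2-(4-methoxy-3-(methoxymethoxy)phenyl)ethyl]phenoxy}benzene | COCOc1cc(CCc2cccc(Oc3ccc(CCc4ccc(Br)cc4)cc3OCc3ccccc3)c2)ccc1OC
F6 | step 12 | 5-[2-(3-{2-(benzyloxy)-4-[2-(4-bromophenyl)ethyl]phenoxy}phenyl)ethyl]-2-methoxyphenol | COc1ccc(CCc2cccc(Oc3ccc(CCc4ccc(Br)cc4)cc3OCc3ccccc3)c2)cc1O
F7 | step 12 | O-benzylpakyonol | COc1ccc2cc1Oc1ccc(cc1)CCc1ccc(c(OCc3ccccc3)c1)Oc1cccc(c1)CC2
F8 | step 14 | bromo dichloro pakyonol (19 with free OH on ring C) | COc1c(Br)cc2cc1Oc1c(Cl)cc(cc1Cl)CCc1ccc(c(O)c1)Oc1cccc(c1)CC2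
F9 | step 5 | 3-(benzyloxy)-4-fluorobenzonitrile | N#Cc1ccc(F)c(OCc2ccccc2)c1
F10 | step 5 | 3-(benzyloxy)-4-{3-[2-(3,5-dibromo-4-(methoxymethoxy)phenyl)ethenyl]phenoxy}benzonitrile, E/Z mixture | N#Cc1ccc(Oc2cccc(C=Cc3cc(Br)c(OCOC)c(Br)c3)c2)c(OCc2ccccc2)c1
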